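**Retrosynthetic overview** (lignan numbering: C8 and C8' carry the benzyl groups, C9 is the lactone CH2, C9' the lactone C=O)

1. The trans-(3R,4R) lactone comes from its C3-epimeric mixture by base equilibration, so only the non-enolisable C4 centre needs reagent control.
2. The lactone, the only ring and closed last, comes from a γ-hydroxy tert-butyl ester: O9 closes onto the C9' carboxyl carbon, the same O9–C9' bond that forms in nature when a secoisolariciresinol-type diol becomes a matairesinol-type lactone.
3. The γ-hydroxy ester comes from LiBH4 reduction of a 2,3-dibenzylsuccinate with an N-acyl oxazolidinone at one end and a tert-butyl ester at the other; only the trimethoxyphenyl-side carboxyl is reduced, which fixes the regiochemistry.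
4. The succinate comes from C8–C8' bond formation by one-electron oxidative cross-coupling of two C6–C3 enolates, the chemical counterpart of phenylpropanoid 8–8' radical coupling, with an (S)-benzyl oxazolidinone in the dirigent role.
5. The enolate precursors come from 3-(3,4,5-trimethoxyphenyl)propanoic acid plus (S)-4-benzyl-2-oxazolidinone, and from dihydroferulic acid plus isobutylene.

Assumption: the three starting materials 1, 2 and 5 are bought as catalogue compounds, and LiN(iPr)2 is used as a commercial solution.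

**Route**

Step 1
Reactants: 1 3-(3,4,5-trimethoxyphenyl)propanoic acid; 2 (S)-4-benzyl-2-oxazolidinone
Product: 4 (S)-4-benzyl-3-[3-(3,4,5-trimethoxyphenyl)propanoyl]oxazolidin-2-one, via mixed pivalic anhydride 3 (not isolated)
Conditions: PivCl (1.1 equiv), Et3N (2.5 equiv), THF, −20 °C, 1 h; then LiCl (1.1 equiv), 2 (1.0 equiv), −20 °C → rt, 6 h
Reagents that add atoms: none
Why: Mixed-anhydride N-acylation of an oxazolidinone (pivaloyl chloride activation, LiCl/Et3N-promoted acyl transfer), in which the hindered pivaloyl carbonyl steers the nitrogen onto the arylpropanoyl carbonyl and no stereocenter is formed or touched.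

Step 2
Reactants: 5 3-(4-hydroxy-3-methoxyphenyl)propanoic acid (dihydroferulic acid)
Product: 6 tert-butyl 3-(4-tert-butoxy-3-methoxyphenyl)propanoate
Conditions: isobutylene (condensed, ca. 20 equiv), conc. H2SO4 (0.2 equiv), CH2Cl2, sealed pressure vessel, −20 °C → rt, 72 h; aq. NaHCO3
Reagents that add atoms: isobutylene (2-methylpropene), CC(C)=C
Why: Acid-catalysed Markovnikov addition of both the carboxylic acid and the phenol O–H to isobutylene (tert-butyl ester and aryl tert-butyl ether formation, as in the standard preparation of O-tert-butyl tyrosine tert-butyl esters), with O-alkylation kinetically preferred over ring alkylation at or below room temperature and no stereocenter involved.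

Step 3
Reactants: 4 (S)-4-benzyl-3-[3-(3,4,5-trimethoxyphenyl)propanoyl]oxazolidin-2-one; 6 tert-butyl 3-(4-tert-butoxy-3-methoxyphenyl)propanoate
Product: 9 tert-butyl (2RS,3R)-3-{[(4S)-4-benzyl-2-oxo-1,3-oxazolidin-3-yl]carbonyl}-2-(4-tert-butoxy-3-methoxybenzyl)-4-(3,4,5-trimethoxyphenyl)butanoate, via imide lithium enolate 7 (not isolated), via ester lithium enolate 8 (not isolated)
Conditions: 4 (1.0 equiv), 6 (1.2 equiv), LiN(iPr)2 (2.2 equiv), THF, −78 °C, 40 min; then Fe(acac)3 (2.2 equiv) in THF, −78 °C → rt, 1 h; aq. NH4Cl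
Reagents that add atoms: none
Why: Oxidative enolate heterocoupling, in which trivalent iron oxidises the mixed lithium enolates by one electron, the α-ester radical adds to the chelated Z-enolate 7 on the face opposite the 4-benzyl group of the auxiliary (the facial sense of Evans alkylation) and a second one-electron oxidation completes the C8–C8' bond, so C3 is set as R by the auxiliary while C2 forms as an epimeric mixture that is corrected in step 5.

Step 4
Reactants: 9 tert-butyl (2RS,3R)-3-{[(4S)-4-benzyl-2-oxo-1,3-oxazolidin-3-yl]carbonyl}-2-(4-tert-butoxy-3-methoxybenzyl)-4-(3,4,5-trimethoxyphenyl)butanoate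
Product: 10 tert-butyl (2RS,3R)-2-(4-tert-butoxy-3-methoxybenzyl)-3-(hydroxymethyl)-4-(3,4,5-trimethoxyphenyl)butanoate
Conditions: LiBH4 (2.0 equiv), THF, 0 °C → rt, 3 h; sat. aq. NH4Cl
Reagents that add atoms: none
Why: Chemoselective hydride reduction of an N-acyl oxazolidinone (reductive auxiliary removal with LiBH4), in which the activated exocyclic imide carbonyl is reduced to the primary alcohol while the tert-butyl ester is untouched, and C3 keeps its configuration because nothing is enolised.

Step 5
Reactants: 10 tert-butyl (2RS,3R)-2-(4-tert-butoxy-3-methoxybenzyl)-3-(hydroxymethyl)-4-(3,4,5-trimethoxyphenyl)butanoate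
Product: 12 (3R,4R)-3-(4-hydroxy-3-methoxybenzyl)-4-(3,4,5-trimethoxybenzyl)dihydrofuran-2(3H)-one, via lactone epimer mixture 11 (not isolated)
Conditions: TFA/CH2Cl2 (1:1), Et3SiH (5 equiv), 0 °C → rt, 3 h; evaporate; then DBU (5 equiv), toluene, 90 °C, 12 h, under Ar; 1 M HCl work-up
Reagents that add atoms: none
Why: Acidolysis of both tert-butyl groups with acid-catalysed lactonisation of the γ-hydroxy ester (O9 onto the C9' acyl carbon, tert-butyl cations reduced to isobutane by Et3SiH) followed by DBU-mediated α-epimerisation of the lactone, in which the non-enolisable C4 stays R and the enolisable C3 equilibrates to the thermodynamically favoured trans arrangement, which is 3R.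

**Compound list**

1 | 3-(3,4,5-trimethoxyphenyl)propanoic acid | COc1cc(CCC(=O)O)cc(OC)c1OC | starting material
2 | (S)-4-benzyl-2-oxazolidinone | O=C1N[C@@H](Cc2ccccc2)CO1 | starting material
3 | 2,2-dimethylpropanoic 3-(3,4,5-trimethoxyphenyl)propanoic anhydride (mixed pivalic anhydride) | COc1cc(CCC(=O)OC(=O)C(C)(C)C)cc(OC)c1OC | intermediate
4 | (S)-4-benzyl-3-[3-(3,4,5-trimethoxyphenyl)propanoyl]oxazolidin-2-one | COc1cc(CCC(=O)N2[C@@H](Cc3ccccc3)COC2=O)cc(OC)c1OC | intermediate
5 | 3-(4-hydroxy-3-methoxyphenyl)propanoic acid (dihydroferulic acid) | COc1cc(CCC(=O)O)ccc1O | starting material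
6 | tert-butyl 3-(4-tert-butoxy-3-methoxyphenyl)propanoate | COc1cc(CCC(=O)OC(C)(C)C)ccc1OC(C)(C)C | intermediate
7 | lithium (Z)-enolate of 4: lithium (Z)-1-[(4S)-4-benzyl-2-oxo-1,3-oxazolidin-3-yl]-3-(3,4,5-trimethoxyphenyl)prop-1-en-1-olate | COc1cc(C/C=C(\O[Li])N2[C@@H](Cc3ccccc3)COC2=O)cc(OC)c1OC | intermediate
8 | lithium enolate of 6: lithium 1-tert-butoxy-3-(4-tert-butoxy-3-methoxyphenyl)prop-1-en-1-olate (mainly the isomer with the benzylic CH2 trans to OLi) | COc1cc(C/C=C(/O[Li])OC(C)(C)C)ccc1OC(C)(C)C | intermediate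
9 | tert-butyl (2RS,3R)-3-{[(4S)-4-benzyl-2-oxo-1,3-oxazolidin-3-yl]carbonyl}-2-(4-tert-butoxy-3-methoxybenzyl)-4-(3,4,5-trimethoxyphenyl)butanoate (C2 epimers) | COc1cc(CC(C(=O)OC(C)(C)C)[C@@H](Cc2cc(OC)c(OC)c(OC)c2)C(=O)N2[C@@H](Cc3ccccc3)COC2=O)ccc1OC(C)(C)C | intermediate
10 | tert-butyl (2RS,3R)-2-(4-tert-butoxy-3-methoxybenzyl)-3-(hydroxymethyl)-4-(3,4,5-trimethoxyphenyl)butanoate (C2 epimers) | COc1cc(CC(C(=O)OC(C)(C)C)[C@@H](Cc2cc(OC)c(OC)c(OC)c2)CO)ccc1OC(C)(C)C | intermediate
11 | (3RS,4R)-3-(4-hydroxy-3-methoxybenzyl)-4-(3,4,5-trimethoxybenzyl)dihydrofuran-2(3H)-one (cis/trans mixture) | COc1cc(CC2C(=O)OC[C@@H]2Cc2cc(OC)c(OC)c(OC)c2)ccc1O | intermediate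
12 | (3R,4R)-3-(4-hydroxy-3-methoxybenzyl)-4-(3,4,5-trimethoxybenzyl)dihydrofuran-2(3H)-one (trans) | COc1cc(C[C@H]2C(=O)OC[C@@H]2Cc2cc(OC)c(OC)c(OC)c2)ccc1O | target

**Summary**

Total step count: 5. Longest linear sequence: 4 steps (1 → 4 → 9 → 10 → 12, or 5 → 6 → 9 → 10 → 12).

Steps most likely to fail, with fallbacks:

Step 3 is the riskiest: homodimers of either enolate compete, the expected yield is only moderate (about 50%), and facial control at C3 may be incomplete. The fallback replaces the radical coupling by a two-electron displacement; it sets out from 6 and comes back to the route at 9. Enolate 8 is hydroxylated with 2-(phenylsulfonyl)-3-phenyloxaziridine (THF, −78 °C) to give racemic tert-butyl 3-(4-tert-butoxy-3-methoxyphenyl)-2-hydroxypropanoate F1. This is converted with Tf2O and 2,6-lutidine (CH2Cl2, −78 °C) into tert-butyl 3-(4-tert-butoxy-3-methoxyphenyl)-2-[(trifluoromethylsulfonyl)oxy]propanoate F2. Enolate 7 then displaces the triflate (THF, −78 °C → −20 °C) with the same auxiliary-controlled facial selectivity to give 9; the configuration at C2 is again irrelevant because step 5 equilibrates it.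

Step 2 may give ring tert-butylation or incomplete O-alkylation of the guaiacol oxygen flanked by the methoxy group. The fallback uses two separate alkylations without isobutylene or strong Brønsted acid; it sets out from 5 and comes back at 6. tert-Butyl 2,2,2-trichloroacetimidate (CH2Cl2/cyclohexane, rt) esterifies only the carboxylic acid to give tert-butyl 3-(4-hydroxy-3-methoxyphenyl)propanoate F3, and the phenol is then etherified with Boc2O and catalytic Sc(OTf)3 (CH2Cl2, rt) to give 6.

Step 4 may suffer hydride attack at the ring carbonyl of the hindered imide (ring-opened hydroxy amide) or sluggish reduction. The fallback is hydrolysis followed by acid-selective reduction; it sets out from 9 and comes back at 10. LiOH/H2O2 (THF/H2O, 0 °C) cleaves the auxiliary to give (2R,3RS)-4-tert-butoxy-3-(4-tert-butoxy-3-methoxybenzyl)-4-oxo-2-(3,4,5-trimethoxybenzyl)butanoic acid F4, and BH3·SMe2 (THF, 0 °C → rt) reduces the free carboxylic acid, not the tert-butyl ester, to give 10.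

**Further compounds**

F1 | step 3 | tert-butyl 3-(4-tert-butoxy-3-methoxyphenyl)-2-hydroxypropanoate (racemic) | COc1cc(CC(O)C(=O)OC(C)(C)C)ccc1OC(C)(C)C
F2 | step 3 | tert-butyl 3-(4-tert-butoxy-3-methoxyphenyl)-2-[(trifluoromethylsulfonyl)oxy]propanoate (racemic) | COc1cc(CC(OS(=O)(=O)C(F)(F)F)C(=O)OC(C)(C)C)ccc1OC(C)(C)C
F3 | step 2 | tert-butyl 3-(4-hydroxy-3-methoxyphenyl)propanoate | COc1cc(CCC(=O)OC(C)(C)C)ccc1O
F4 | step 4 | (2R,3RS)-4-tert-butoxy-3-(4-tert-butoxy-3-methoxybenzyl)-4-oxo-2-(3,4,5-trimethoxybenzyl)butanoic acid | COc1cc(CC(C(=O)OC(C)(C)C)[C@@H](Cc2cc(OC)c(OC)c(OC)c2)C(=O)O)ccc1OC(C)(C)C
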